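The route rests on cutting the aryl ether bond O–C4', which joins the C8 oxygen to ring B at the carbon flanked by the C3' and C5' methoxy groups. Because this cut leaves the oxygen on C8, the C8 stereocentre can be taken unchanged from (S)-lactic acid. In one operation a copper-catalysed Ullmann O-arylation joins (S)-N,N-dimethyllactamide to 5-allyl-2-iodo-1,3-dimethoxybenzene. This delivers all of ring B with its allyl group, and an amide that next acts as acyl donor for ring A. The iodide is made by bromine–lithium exchange, not by deprotonation, and C7 is set last by chelation-controlled reduction to the erythro (7R,8S) alcohol.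

Key step: step 5

Assumption: neolignan numbering is used (ring A = 3,4-dimethoxyphenyl on C7; C8 = ether-bearing methine; C9 = methyl; ring B = 4-allyl-2,6-dimethoxyphenyl, C4' its oxygen-bearing carbon), and the target SMILES is read as (7R,8S), the erythro isomer.

Remarks on the chemistry:
- With C8 fixed as (S), the erythro alcohol is the product of chelation-controlled hydride delivery to the C7 ketone. Felkin–Anh delivery would give the threo (7S,8S) isomer, so a chelating hydride is used in step 7.
- The aryl iodide is not made by deprotonating 1-allyl-3,5-dimethoxybenzene. Its benzylic-allylic CH2 is more acidic than the ring C–H between the methoxy groups, so a butyllithium base would risk allyl-anion formation and isomerisation to the propenyl arene.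

Step 1
Reactants: 1 ethyl (S)-lactate
Product: 2 (S)-N,N-dimethyllactamide
Conditions: Me2NH (anhydrous, 3 equiv), MeOH, sealed vessel, 60–70 °C
Reagents that add atoms: dimethylamine, CNC
Why: Aminolysis of an α-hydroxy ester by an unhindered secondary amine runs under essentially neutral conditions, so the lactate stereocentre is not touched.

Step 2
Reactants: 3 (4-bromo-3,5-dimethoxyphenyl)methanol
Product: 4 2-bromo-5-(bromomethyl)-1,3-dimethoxybenzene
Conditions: PBr3 (0.4 equiv), CH2Cl2, 0 °C to rt
Reagents that add atoms: phosphorus tribromide, BrP(Br)Br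
Why: Conversion of a primary, electron-rich benzylic alcohol into its bromide with PBr3 (phosphite ester, then SN2 displacement by bromide) is reliable and leaves the aryl bromide alone.

Step 3
Reactants: 4 2-bromo-5-(bromomethyl)-1,3-dimethoxybenzene
Product: 5 5-allyl-2-bromo-1,3-dimethoxybenzene
Conditions: CH2=CHMgBr (1.5 equiv), CuI (10 mol%), 2,2'-bipyridyl (10 mol%), THF, −10 °C to rt
Reagents that add atoms: vinylmagnesium bromide, C=C[Mg]Br
Why: A copper-catalysed Kumada-type sp3–sp2 coupling of the benzylic bromide with the vinyl Grignard reagent should give the allylarene directly, the hindered aryl C–Br bond being inert to both the Grignard reagent and the cuprate at this temperature.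

Step 4
Reactants: 5 5-allyl-2-bromo-1,3-dimethoxybenzene
Product: 7 5-allyl-2-iodo-1,3-dimethoxybenzene, via (4-allyl-2,6-dimethoxyphenyl)lithium 6 (not isolated)
Conditions: n-BuLi (1.05 equiv), THF, −78 °C, 15 min; then I2 (1.2 equiv) in THF, −78 °C to 0 °C; aq. Na2S2O3
Reagents that add atoms: iodine, II
Why: Bromine–lithium exchange at −78 °C is far faster than deprotonation of the benzylic-allylic CH2, so the aryllithium held between two chelating methoxy groups should form cleanly and be iodinated before any proton transfer can isomerise the allyl group.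

Step 5
Reactants: 2 (S)-N,N-dimethyllactamide; 7 5-allyl-2-iodo-1,3-dimethoxybenzene
Product: 8 (S)-2-(4-allyl-2,6-dimethoxyphenoxy)-N,N-dimethylpropanamide
Conditions: CuI (10 mol%), 3,4,7,8-tetramethyl-1,10-phenanthroline (20 mol%), Cs2CO3 (2 equiv), 2 in excess (2 equiv), 4 Å molecular sieves, toluene, 100 °C, Ar
Reagents that add atoms: none
Why: Cs2CO3 turns the hydroxyl of 2 into an alkoxide on the phenanthroline-bound monovalent copper centre, the C–I bond of 7 adds oxidatively to give an aryl(alkoxo) trivalent-copper species, and reductive elimination forms the O–C4' bond. The closest known reaction type is the Ullmann-type copper-catalysed O-arylation of secondary aliphatic alcohols with aryl iodides under CuI, a phenanthroline ligand and Cs2CO3; a doubly ortho-substituted, electron-rich iodide sits at the edge of that scope. No ring is closed and no stereocentre is created: the C8–O bond is never broken, so the (S) configuration of 2 is carried into 8 unchanged. The step needs C–O reductive elimination to outrun β-hydride loss from the copper alkoxide (which would reduce 7 to the arene), and it needs C8 to stay configurationally intact. The tertiary amide offers no N–H for competing N-arylation, its α-hydrogen is too weakly acidic for heterogeneous Cs2CO3 in toluene, and its carbonyl together with an ortho methoxy group of 7 can hold copper close to the hindered C4' position. The allyl group is not expected to react with monovalent copper or carbonate.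

Step 6
Reactants: 8 (S)-2-(4-allyl-2,6-dimethoxyphenoxy)-N,N-dimethylpropanamide; 9 4-bromo-1,2-dimethoxybenzene
Product: 12 (S)-2-(4-allyl-2,6-dimethoxyphenoxy)-1-(3,4-dimethoxyphenyl)propan-1-one, via (3,4-dimethoxyphenyl)magnesium bromide 10 (not isolated), via bromomagnesium hemiaminal alkoxide 11 (not isolated)
Conditions: 9, Mg turnings, THF, 40 °C; then 8, THF, 0 °C to rt; cold 1 M HCl, 0 °C
Reagents that add atoms: none
Why: In this Grignard acylation by a tertiary α-alkoxy amide the magnesium-chelated tetrahedral adduct should persist until the acidic quench, which prevents over-addition and keeps the enolisable α-aryloxy ketone, and hence C8, away from the basic organometallic.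

Step 7
Reactants: 12 (S)-2-(4-allyl-2,6-dimethoxyphenoxy)-1-(3,4-dimethoxyphenyl)propan-1-one
Product: 13 (1R,2S)-2-(4-allyl-2,6-dimethoxyphenoxy)-1-(3,4-dimethoxyphenyl)propan-1-ol (target, erythro, 7R,8S)
Conditions: Zn(BH4)2 (Et2O solution, 1.5 equiv), Et2O, −30 °C to 0 °C; then H2O
Reagents that add atoms: none
Why: In this chelation-controlled (Cram-chelate) ketone reduction divalent zinc bridges the carbonyl oxygen and the C8 ether oxygen, hydride arrives from the face bearing the C8 hydrogen and not the methyl group, and C7 is thereby set as (R), erythro to the (S) centre at C8.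

Compound list
1 | ethyl (S)-lactate | CCOC(=O)[C@H](C)O | starting material
2 | (S)-N,N-dimethyllactamide, (2S)-2-hydroxy-N,N-dimethylpropanamide | C[C@H](O)C(=O)N(C)C | intermediate
3 | (4-bromo-3,5-dimethoxyphenyl)methanol | COc1cc(CO)cc(OC)c1Br | starting material
4 | 2-bromo-5-(bromomethyl)-1,3-dimethoxybenzene | COc1cc(CBr)cc(OC)c1Br | intermediate
5 | 5-allyl-2-bromo-1,3-dimethoxybenzene | C=CCc1cc(OC)c(Br)c(OC)c1 | intermediate
6 | (4-allyl-2,6-dimethoxyphenyl)lithium (not isolated) | C=CCc1cc(OC)c([Li])c(OC)c1 | intermediate
7 | 5-allyl-2-iodo-1,3-dimethoxybenzene | C=CCc1cc(OC)c(I)c(OC)c1 | intermediate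
8 | (S)-2-(4-allyl-2,6-dimethoxyphenoxy)-N,N-dimethylpropanamide | C=CCc1cc(OC)c(O[C@@H](C)C(=O)N(C)C)c(OC)c1 | intermediate
9 | 4-bromo-1,2-dimethoxybenzene | COc1ccc(Br)cc1OC | starting material
10 | (3,4-dimethoxyphenyl)magnesium bromide (not isolated) | COc1ccc([Mg]Br)cc1OC | intermediate
11 | bromomagnesium (2S)-2-(4-allyl-2,6-dimethoxyphenoxy)-1-(3,4-dimethoxyphenyl)-1-(dimethylamino)propan-1-olate, hemiaminal carbon undefined (not isolated) | C=CCc1cc(OC)c(O[C@@H](C)C(O[Mg]Br)(N(C)C)c2ccc(OC)c(OC)c2)c(OC)c1 | intermediate
12 | (S)-2-(4-allyl-2,6-dimethoxyphenoxy)-1-(3,4-dimethoxyphenyl)propan-1-one | C=CCc1cc(OC)c(O[C@@H](C)C(=O)c2ccc(OC)c(OC)c2)c(OC)c1 | intermediate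
13 | (1R,2S)-2-(4-allyl-2,6-dimethoxyphenoxy)-1-(3,4-dimethoxyphenyl)propan-1-ol | C=CCc1cc(OC)c(O[C@@H](C)[C@H](O)c2ccc(OC)c(OC)c2)c(OC)c1 | target

Total step count: 7
Longest linear sequence: 6 steps (3 → 4 → 5 → 7 → 8 → 12 → 13; steps 2 to 7)

Steps most likely to fail

1. Step 5. Reductive elimination at the doubly ortho-substituted C4' may be too slow, so that β-hydride loss from the copper alkoxide reduces the iodide, or the chelating hydroxy amide ties up the catalyst. Prolonged heating with carbonate could also erode the configuration at C8. The fallback forms the C8–O bond instead of the O–C4' bond, by displacement with inversion. It sets out from 5: bromine–lithium exchange (n-BuLi, THF, −78 °C) gives 6, which is trapped with B(OMe)3 as dimethyl (4-allyl-2,6-dimethoxyphenyl)boronate F1. Oxidation in the same flask with NaOH/H2O2 at 0 °C should give 4-allyl-2,6-dimethoxyphenol F2, a phenol that can also be bought. A Mitsunobu reaction of F2 with methyl (R)-lactate (PPh3, DIAD, THF, 0 °C to rt) should invert the lactate carbon and give methyl (S)-2-(4-allyl-2,6-dimethoxyphenoxy)propanoate F3. Aminolysis of F3 with Me2NH in MeOH (sealed, 40–50 °C) comes back to the route at 8.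

2. Step 7. Facial selectivity may be poor if divalent zinc does not chelate the hindered, weakly basic aryl ether oxygen fully, and slow hydroboration of the allyl group could compete if the reduction is sluggish. The fallback accepts the opposite, non-chelated selectivity and then inverts C7. It sets out from 12: LiBH(sec-Bu)3 in THF at −78 °C should give, by Felkin–Anh delivery, (1S,2S)-2-(4-allyl-2,6-dimethoxyphenoxy)-1-(3,4-dimethoxyphenyl)propan-1-ol F4. Mitsunobu inversion with 4-nitrobenzoic acid (PPh3, DIAD, THF, 0 °C) should give (1R,2S)-2-(4-allyl-2,6-dimethoxyphenoxy)-1-(3,4-dimethoxyphenyl)propyl 4-nitrobenzoate F5. Methanolysis (K2CO3, MeOH, rt) comes back to the route at 13.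

3. Step 6. The Grignard reagent may enolise the amide or prematurely released ketone, with loss of configuration at C8, or addition to the hindered amide may stall; early collapse of the tetrahedral adduct would allow over-addition. The fallback replaces acyl substitution by aldehyde addition followed by oxidation. It sets out from 8: partial reduction with LiAlH(OEt)3 (Et2O, 0 °C) should give (S)-2-(4-allyl-2,6-dimethoxyphenoxy)propanal F6, used at once. Addition of 10 in THF at −78 °C should give (2S)-2-(4-allyl-2,6-dimethoxyphenoxy)-1-(3,4-dimethoxyphenyl)propan-1-ol F7 as a mixture of C1 epimers. Dess–Martin oxidation (NaHCO3-buffered, CH2Cl2, 0 °C to rt) comes back to the route at 12.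

Further compounds
F1 | step 5 | dimethyl (4-allyl-2,6-dimethoxyphenyl)boronate | C=CCc1cc(OC)c(B(OC)OC)c(OC)c1
F2 | step 5 | 4-allyl-2,6-dimethoxyphenol | C=CCc1cc(OC)c(O)c(OC)c1
F3 | step 5 | methyl (S)-2-(4-allyl-2,6-dimethoxyphenoxy)propanoate | C=CCc1cc(OC)c(O[C@@H](C)C(=O)OC)c(OC)c1
F4 | step 7 | (1S,2S)-2-(4-allyl-2,6-dimethoxyphenoxy)-1-(3,4-dimethoxyphenyl)propan-1-ol | C=CCc1cc(OC)c(O[C@@H](C)[C@@H](O)c2ccc(OC)c(OC)c2)c(OC)c1
F5 | step 7 | (1R,2S)-2-(4-allyl-2,6-dimethoxyphenoxy)-1-(3,4-dimethoxyphenyl)propyl 4-nitrobenzoate | C=CCc1cc(OC)c(O[C@@H](C)[C@H](OC(=O)c2ccc(cc2)[N+](=O)[O-])c3ccc(OC)c(OC)c3)c(OC)c1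
F6 | step 6 | (S)-2-(4-allyl-2,6-dimethoxyphenoxy)propanal | C=CCc1cc(OC)c(O[C@@H](C)C=O)c(OC)c1
F7 | step 6 | (2S)-2-(4-allyl-2,6-dimethoxyphenoxy)-1-(3,4-dimethoxyphenyl)propan-1-ol, C1 epimers | C=CCc1cc(OC)c(O[C@@H](C)C(O)c2ccc(OC)c(OC)c2)c(OC)c1
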